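At 5.0 d, the time of reading, I want the share of Q in what has become Q or J.

| flask | G | D | L | remark | time |
|---|---|---|---|---|---|
| south | 0.050 M (fed, over 6.0 h) | 0.11 mM | 42 µM | run made earlier; the fed solution adds 0.50 times the starting volume |  |
| south-east | 0.050 M (fed, over 6.0 h) | 0.11 mM | 110 µM | run made earlier; the fed solution adds 0.50 times the starting volume |  |
| south-west | 0.050 M (fed, over 6.0 h) | 0.11 mM | 200 µM | run made earlier; the fed solution adds 0.50 times the starting volume |  |
| birch | 0.050 M (fed, over 6.0 h) | 0.11 mM | 50 µM | the fed solution adds 0.50 times the starting volume | 5.0 d |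
| ash | 0.050 M (fed, over 6.0 h) | 0.11 mM | 80 µM | the fed solution adds 0.50 times the starting volume | 5.0 d |
| maple | 0.050 M (fed, over 6.0 h) | 0.11 mM | 120 µM | the fed solution adds 0.50 times the starting volume | 5.0 d |
| oak | 0.050 M (fed, over 6.0 h) | 0.11 mM | 150 µM | the fed solution adds 0.50 times the starting volume | 5.0 d |
| cedar | 0.050 M (fed, over 6.0 h) | 0.11 mM | 250 µM | the fed solution adds 0.50 times the starting volume | 5.0 d |

* share of Q in all that became Q or J for birch, ash, maple, oak, cedar, in this order
* the course of these numbers from the first flask to the last (falls all the way / rises, then falls / rises all the way / falls, then rises / hardly changes)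

- charges are per starting volume, the dose included; the dosed solution carries all of it
- steps thought possible: D + L -> E; D + Z -> D + J; G <-> Z; 2 D <-> X; G + D -> D + Q
- "hardly changes" means that all values lie within two and a half points (for a concentration: within two and a half percent of the largest)

Birch, ash, maple, oak and cedar differ in cL, so I begin with the step D + L -> E. It takes one L for one D, and the feed dilutes both alike, so I carry the equivalence ratio ρ, the L charged per D charged: ρ = cL/cD, 0.455 in birch, 0.727 in ash, 1.09 in maple, 1.36 in oak and 2.27 in cedar. The zero of this scale is ρ = 1. Below it L is the limiting reagent, and if the step runs to its end, E holds a part ρ of the catalyst. Above it D is limiting, and at that end a part 1 − 1/ρ of L stays, which is 56.0% of the L charged in cedar.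

- south (time / d: Q / %, J / %, G / %): 1.04: 8.9, 1.2, 69.4; 2.08: 12.7, 4.4, 48.5; 3.00: 15.2, 6.8, 35.4; 4.00: 17.2, 10.8, 25.5; 5.00: 18.8, 14.7, 18.6
- south-east (time / d: Q / %, J / %, G / %): 1.04: 1.6, 0.1, 75.8; 2.08: 2.3, 0.6, 56.0; 3.00: 2.1, 0.6, 44.4; 4.00: 1.9, 0.7, 33.4; 5.00: 2.7, 0.7, 25.8
- south-west (time / d: Q / %, J / %, G / %): 0.417: 0.2, 0, 91.6; 0.833: 0.1, 0, 81.3; 1.25: 0, 0, 72.8; 2.50: 0.3, 0.4, 51.0; 5.00: 0.1, 0, 26.8

(each reading ± 0.3 percentage points)

South stands below the zero, at ρ = 0.382. In south, Q reads 8.9% and J 1.2% at 1.04 d, but between 4.00 d and 5.00 d J gains 3.9 percentage points and Q 1.6 points, and the share reads 56.1% at 5.00 d. South-east stands at ρ = 1.00, and there Q reads 2.7% and J 0.7%, a share of 79.4%, but from small amounts. South-west, at ρ = 1.82, reads Q 0.1% against a scatter of 0.3 points, so it gives no usable share. I therefore commit to two levels: near 56.1% for birch and ash, near 79.4% for maple, oak and cedar.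

The forecast, above my upper level from maple on, gives 56%, 55%, 85%, 94% and 98%, a course that falls, then rises, with the remark “These high-L shares rest on tiny amounts”.

The flasks give 55.4%, 52.7%, 74.4%, 80.1% and 82.3%, a course that falls, then rises.

    D + L → E (k = 13000 /M/h)
    D + Z → D + J (k = 350 /M/h)
    G ⇌ Z (K = 17.0, k = 0.0120 /h)
    2 D ⇌ X (K = 1.80 × 10⁵ /M, k = 1300 /M/h)
    G + D → D + Q (k = 260 /M/h)

My upper level stands 5 points above maple, and birch lies near my lower one. The row turns at cL = 86 µM, which is ρ = 0.786, with a share of 52.3%. In birch, ρ = 0.455 goes with E at 45.5% of the catalyst at 5.00 d. In cedar, ρ = 2.27 gave 56.0% of L left, and at 50.0 d L stands at 56.0% of its charge.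

(The readings stem from a simulated flask with constants of no real substance.)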